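The two benzene rings are not cut at the last stage: both are taken back to their dihydro forms, so the final step makes no skeletal bond and only removes one H2 from each ring.
What allows this: each ring carries its two oxygen atoms at C1 and C3 and the C14 chain at C5, so ring B is the dehydrogenated form of a 5-alkylcyclohexane-1,3-dione and ring A that of its mono methyl enol ether (a 5-alkyl-3-methoxycyclohex-2-en-1-one). C5 still bears a hydrogen, and the one O-methyl group that distinguishes the two chain ends is stored as enol ether against free dione, with no protecting group.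
Each six-membered ring is then cut at C4–C5 (Michael addition) and C2–C3 (Claisen closure) into a malonate and an (E)-methyl enone, whose C5=C6 bond is cut by a Wittig disconnection to an aldehyde and acetonylidenetriphenylphosphorane.
Forward: hexadecanolide supplies all sixteen chain carbons (the fourteen CH2 groups and both C5 ring carbons); ring A is built at the aldehyde end and fixed as its methyl enol ether, the alcohol end is oxidised and ring B is built there, and both rings are aromatised together last.
Stereochemistry: the target has no stereocentre; the ring centres made on the way form without control and vanish on aromatisation, and the E geometry of both enones comes from the stabilised ylide and is consumed in the Michael additions.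

Key step: step 9

Remark on the chemistry: every compound with a cyclohexane-1,3-dione unit is drawn and named as the diketone although it will exist largely as its enol; the chain-bearing ring carbons are racemic throughout.

Step 1
Reactants: 1 hexadecanolide (oxacycloheptadecan-2-one)
Product: 2 16-hydroxyhexadecanal
Conditions: iBu2AlH (1.1 equiv), CH2Cl2, −78 °C; then MeOH, aq. potassium sodium tartrate (KNaC4H4O6); crude product used directly
Reagents that add atoms: none
Why: Partial reduction of a lactone with iBu2AlH stops at the aluminium hemiacetal at −78 °C, and the large-ring lactol released on work-up has no reason to stay closed and opens to the hydroxy aldehyde.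

Step 2
Reactants: 2 16-hydroxyhexadecanal; 3 1-(triphenylphosphoranylidene)propan-2-one
Product: 4 (E)-19-hydroxynonadec-3-en-2-one
Conditions: THF, 65 °C
Reagents that add atoms: none
Why: Wittig olefination with the stabilised acetonyl ylide tolerates the free alcohol and should give the E enone, the geometry expected for a stabilised ylide.

Step 3
Reactants: 4 (E)-19-hydroxynonadec-3-en-2-one; 5 dimethyl malonate
Product: 9 5-(15-hydroxypentadecyl)cyclohexane-1,3-dione, via open-chain Michael adduct 6 (not isolated), via cyclic keto ester 7 (not isolated), via cyclic keto acid 8 (not isolated)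
Conditions: NaOMe, MeOH, 65 °C; then aq. NaOH, 80 °C; then HCl to pH 1, 90 °C
Reagents that add atoms: none
Why: This is the classical Michael–Claisen annulation to 5-alkylcyclohexane-1,3-diones (malonate conjugate addition, Dieckmann-type closure of the methyl ketone enolate on one ester, saponification, decarboxylation of the β-keto acid); the free alcohol only exchanges reversibly with the esters and is restored by the hydroxide stage, and the C5 centre forms as a racemate.

Step 4
Reactants: 9 5-(15-hydroxypentadecyl)cyclohexane-1,3-dione
Product: 10 5-(15-hydroxypentadecyl)-3-methoxycyclohex-2-en-1-one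
Conditions: MeOH, TsOH·H2O (cat.), 65 °C
Reagents that add atoms: methanol (CO)
Why: Acid-catalysed enol etherification (a vinylogous Fischer esterification) of the symmetric dione can give only one constitutional isomer, and the primary alcohol does not react under these conditions.

Step 5
Reactants: 10 5-(15-hydroxypentadecyl)-3-methoxycyclohex-2-en-1-one
Product: 11 15-(3-methoxy-5-oxocyclohex-3-en-1-yl)pentadecanal
Conditions: Dess–Martin periodinane, pyridine, CH2Cl2, 0 °C to rt
Reagents that add atoms: none
Why: Dess–Martin oxidation takes a primary alcohol to the aldehyde without over-oxidation, and the pyridine buffer keeps the acetic acid formed from touching the vinylogous ester.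

Step 6
Reactants: 11 15-(3-methoxy-5-oxocyclohex-3-en-1-yl)pentadecanal; 3 1-(triphenylphosphoranylidene)propan-2-one
Product: 12 3-methoxy-5-[(15E)-17-oxooctadec-15-en-1-yl]cyclohex-2-en-1-one
Conditions: THF, 65 °C
Reagents that add atoms: none
Why: In this Wittig olefination the stabilised ylide reacts with the aldehyde only, because the ring carbonyl is a deactivated vinylogous ester, and the E enone is expected.

Step 7
Reactants: 12 3-methoxy-5-[(15E)-17-oxooctadec-15-en-1-yl]cyclohex-2-en-1-one; 13 diallyl malonate
Product: 15 allyl 2-[14-(3-methoxy-5-oxocyclohex-3-en-1-yl)tetradecyl]-4,6-dioxocyclohexane-1-carboxylate, via open-chain Michael adduct 14 (not isolated)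
Conditions: NaH (1.1 equiv), THF, 0 °C then 65 °C; then cold dilute HCl to pH 4
Reagents that add atoms: none
Why: This Michael–Claisen annulation is run with the preformed sodium enolate of the malonate in an aprotic solvent, so the only alkoxide present is the allyloxide expelled on ring closure, which the acidic cyclic product protonates at once and which therefore exchanges neither the allyl ester nor the ring A methyl enol ether; the two new ring centres form as a diastereomer mixture that is erased later.

Step 8
Reactants: 15 allyl 2-[14-(3-methoxy-5-oxocyclohex-3-en-1-yl)tetradecyl]-4,6-dioxocyclohexane-1-carboxylate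
Product: 17 5-[14-(3-methoxy-5-oxocyclohex-3-en-1-yl)tetradecyl]cyclohexane-1,3-dione, via cyclic keto acid 16 (not isolated)
Conditions: Pd(PPh3)4 (5 mol%), HCO2H (3 equiv), Et3N (2 equiv), THF, rt then 50 °C
Reagents that add atoms: none
Why: In this Tsuji deallylation the zerovalent palladium complex adds oxidatively to the allyl ester, formate reduces the π-allyl complex of divalent palladium to propene before the dione enolate can capture it, and the freed β-keto acid loses CO2 on gentle warming in a water-free, weakly acidic medium that neither hydrolyses nor exchanges the methyl enol ether.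

Step 9
Reactants: 17 5-[14-(3-methoxy-5-oxocyclohex-3-en-1-yl)tetradecyl]cyclohexane-1,3-dione
Product: 20 5-[14-(3-hydroxy-5-methoxyphenyl)tetradecyl]benzene-1,3-diol (CID16109872), via half-aromatised phenol dione 18 (not isolated), via half-aromatised resorcinol enone 19 (not isolated)
Conditions: palladium metal on carbon (10% Pd/C), ethylene (1 atm), K2CO3 (1.1 equiv), N,N-dimethylacetamide, 140 °C; then dilute HCl
Reagents that add atoms: none
Why: Each ring binds to the palladium surface as an enolate (ring A through C6 of the vinylogous ester, ring B through C4 of the potassium dione enolate), β-hydride elimination of the C5 hydrogen gives the unsaturated keto tautomer of a phenol, which enolises at once, and ethylene carries the hydrogen off as ethane; the rings react independently, so both half-aromatised compounds 18 and 19 are expected on the way to 20. The closest known reaction type is the heterogeneous palladium-catalysed dehydrogenative aromatisation of cyclohexane-1,3-diones to resorcinols and of 3-alkoxycyclohex-2-en-1-ones to 3-alkoxyphenols with an alkene as hydrogen acceptor, here run on both rings of one molecule. No ring is closed and no skeletal bond is formed: both six-membered rings already exist, each loses one molecule of H2, and the gain of aromaticity drives the change. No stereocentre is created; the two uncontrolled C5 centres of 17 become sp2 carbons. The step needs chemoselectivity, namely that the single methyl group stays on the ring A oxygen: its place was fixed when the symmetric dione 9 was etherified, and K2CO3 holds the ring B dione as its enolate so that no acid is present to catalyse exchange or hydrolysis of the enol ether; regioselectivity is no issue, because loss of H2 across C4–C5 or C5–C6 of either ring leads to the same phenol.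

Compound list
1 | hexadecanolide (oxacycloheptadecan-2-one) | O=C1CCCCCCCCCCCCCCCO1 | starting material
2 | 16-hydroxyhexadecanal | O=CCCCCCCCCCCCCCCCO | intermediate
3 | 1-(triphenylphosphoranylidene)propan-2-one | CC(=O)C=P(c1ccccc1)(c1ccccc1)c1ccccc1 | starting material
4 | (E)-19-hydroxynonadec-3-en-2-one | CC(=O)/C=C/CCCCCCCCCCCCCCCO | intermediate
5 | dimethyl malonate | COC(=O)CC(=O)OC | starting material
6 | dimethyl 2-(19-hydroxy-2-oxononadecan-4-yl)malonate (open-chain Michael adduct) | CC(=O)CC(CCCCCCCCCCCCCCCO)C(C(=O)OC)C(=O)OC | intermediate
7 | methyl 2-(15-hydroxypentadecyl)-4,6-dioxocyclohexane-1-carboxylate (cyclic keto ester) | COC(=O)C1C(=O)CC(=O)CC1CCCCCCCCCCCCCCCO | intermediate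
8 | 2-(15-hydroxypentadecyl)-4,6-dioxocyclohexane-1-carboxylic acid (cyclic keto acid) | OC(=O)C1C(=O)CC(=O)CC1CCCCCCCCCCCCCCCO | intermediate
9 | 5-(15-hydroxypentadecyl)cyclohexane-1,3-dione | O=C1CC(=O)CC(CCCCCCCCCCCCCCCO)C1 | intermediate
10 | 5-(15-hydroxypentadecyl)-3-methoxycyclohex-2-en-1-one | COC1=CC(=O)CC(CCCCCCCCCCCCCCCO)C1 | intermediate
11 | 15-(3-methoxy-5-oxocyclohex-3-en-1-yl)pentadecanal | COC1=CC(=O)CC(CCCCCCCCCCCCCCC=O)C1 | intermediate
12 | 3-methoxy-5-[(15E)-17-oxooctadec-15-en-1-yl]cyclohex-2-en-1-one | COC1=CC(=O)CC(CCCCCCCCCCCCCC/C=C/C(C)=O)C1 | intermediate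
13 | diallyl malonate | C=CCOC(=O)CC(=O)OCC=C | starting material
14 | diallyl 2-[18-(3-methoxy-5-oxocyclohex-3-en-1-yl)-2-oxooctadecan-4-yl]malonate (open-chain Michael adduct) | CC(=O)CC(CCCCCCCCCCCCCCC1CC(=O)C=C(OC)C1)C(C(=O)OCC=C)C(=O)OCC=C | intermediate
15 | allyl 2-[14-(3-methoxy-5-oxocyclohex-3-en-1-yl)tetradecyl]-4,6-dioxocyclohexane-1-carboxylate | C=CCOC(=O)C1C(=O)CC(=O)CC1CCCCCCCCCCCCCCC2CC(=O)C=C(OC)C2 | intermediate
16 | 2-[14-(3-methoxy-5-oxocyclohex-3-en-1-yl)tetradecyl]-4,6-dioxocyclohexane-1-carboxylic acid (cyclic keto acid) | OC(=O)C1C(=O)CC(=O)CC1CCCCCCCCCCCCCCC2CC(=O)C=C(OC)C2 | intermediate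
17 | 5-[14-(3-methoxy-5-oxocyclohex-3-en-1-yl)tetradecyl]cyclohexane-1,3-dione | O=C1CC(=O)CC(CCCCCCCCCCCCCCC2CC(=O)C=C(OC)C2)C1 | intermediate
18 | 5-[14-(3-hydroxy-5-methoxyphenyl)tetradecyl]cyclohexane-1,3-dione (ring A aromatic, ring B still dione) | COc1cc(O)cc(CCCCCCCCCCCCCCC2CC(=O)CC(=O)C2)c1 | intermediate
19 | 5-[14-(3,5-dihydroxyphenyl)tetradecyl]-3-methoxycyclohex-2-en-1-one (ring B aromatic, ring A still enol ether) | COC1=CC(=O)CC(CCCCCCCCCCCCCCc2cc(O)cc(O)c2)C1 | intermediate
20 | 5-[14-(3-hydroxy-5-methoxyphenyl)tetradecyl]benzene-1,3-diol (CID16109872) | COc1cc(O)cc(CCCCCCCCCCCCCCc2cc(O)cc(O)c2)c1 | target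

Total step count: 9
Longest linear sequence: 9 steps (1 to 20)

Steps most likely to fail

Step 9. One ring may stop at the half-aromatised stage, the methyl group may be transferred between rings or lost, or the dione enolate of one molecule may condense with the vinylogous ester of another at the temperature needed. The fallback sets out from 17 and comes back at 20. Treatment of 17 with an excess of LiN(iPr)2 in THF at −78 °C (enolate dianion of the ring B dione, cross-conjugated kinetic enolate of ring A) and then PhSeCl should give the bis-selenide 5-{14-[3-methoxy-5-oxo-6-(phenylselanyl)cyclohex-3-en-1-yl]tetradecyl}-4-(phenylselanyl)cyclohexane-1,3-dione F1, with each selenium on the CH next to the chain-bearing carbon. Oxidation with H2O2 and pyridine in CH2Cl2 at 0 °C, syn elimination of both selenoxides toward C5 and tautomerisation would then give 20.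

Step 8. The π-allyl palladium intermediate may C-allylate the dione enolate in competition with hydride transfer from formate, or the loss of CO2 from the buffered acid may be slow. The fallback sets out from 12 and comes back at 17, with no allyl electrophile involved. Enone 12 is annulated with dibenzyl malonate and NaH in THF through the open-chain adduct dibenzyl 2-[18-(3-methoxy-5-oxocyclohex-3-en-1-yl)-2-oxooctadecan-4-yl]malonate F2 to benzyl 2-[14-(3-methoxy-5-oxocyclohex-3-en-1-yl)tetradecyl]-4,6-dioxocyclohexane-1-carboxylate F3. Hydrogenolysis (H2, palladium metal on carbon, ethyl acetate, rt) should free acid 16 in neutral form with toluene as the only co-product, and warming should give 17.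

Step 7. In the aprotic medium the open-chain Michael adduct may fail to equilibrate to the methyl ketone enolate that has to close the ring, or the enone may undergo retro-Michael reaction or oligomerisation. The fallback sets out from 12 and comes back at 17, at the price of a statistical step.
- Enone 12 is taken through the classical protic annulation with dimethyl malonate 5 and NaOMe in MeOH, where methoxide exchange at the methyl enol ether is degenerate. This passes through the adduct dimethyl 2-[18-(3-methoxy-5-oxocyclohex-3-en-1-yl)-2-oxooctadecan-4-yl]malonate F4 and the ester methyl 2-[14-(3-methoxy-5-oxocyclohex-3-en-1-yl)tetradecyl]-4,6-dioxocyclohexane-1-carboxylate F5.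
- Aqueous NaOH gives the salt of acid 16, and hot HCl then removes CO2 and, unavoidably, the ring A methyl group, to give the symmetric bis-dione 5,5'-(tetradecane-1,14-diyl)bis(cyclohexane-1,3-dione) F6.
- Partial etherification of F6 (MeOH, TsOH, stopped early) would return 17 as the middle component of a statistical mixture. After chromatography, unchanged F6 is reused, and the bis-enol ether 1,14-bis(3-methoxy-5-oxocyclohex-3-en-1-yl)tetradecane F7 is hydrolysed back to F6 with aqueous HCl.

Further compounds
F1 | step 9 | 5-{14-[3-methoxy-5-oxo-6-(phenylselanyl)cyclohex-3-en-1-yl]tetradecyl}-4-(phenylselanyl)cyclohexane-1,3-dione | COC1=CC(=O)C([Se]c2ccccc2)C(CCCCCCCCCCCCCCC3CC(=O)CC(=O)C3[Se]c4ccccc4)C1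
F2 | step 8 | dibenzyl 2-[18-(3-methoxy-5-oxocyclohex-3-en-1-yl)-2-oxooctadecan-4-yl]malonate | CC(=O)CC(CCCCCCCCCCCCCCC1CC(=O)C=C(OC)C1)C(C(=O)OCc2ccccc2)C(=O)OCc3ccccc3
F3 | step 8 | benzyl 2-[14-(3-methoxy-5-oxocyclohex-3-en-1-yl)tetradecyl]-4,6-dioxocyclohexane-1-carboxylate | O=C(OCc1ccccc1)C2C(=O)CC(=O)CC2CCCCCCCCCCCCCCC3CC(=O)C=C(OC)C3
F4 | step 7 | dimethyl 2-[18-(3-methoxy-5-oxocyclohex-3-en-1-yl)-2-oxooctadecan-4-yl]malonate | CC(=O)CC(CCCCCCCCCCCCCCC1CC(=O)C=C(OC)C1)C(C(=O)OC)C(=O)OC
F5 | step 7 | methyl 2-[14-(3-methoxy-5-oxocyclohex-3-en-1-yl)tetradecyl]-4,6-dioxocyclohexane-1-carboxylate | COC(=O)C1C(=O)CC(=O)CC1CCCCCCCCCCCCCCC2CC(=O)C=C(OC)C2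
F6 | step 7 | 5,5'-(tetradecane-1,14-diyl)bis(cyclohexane-1,3-dione) | O=C1CC(=O)CC(CCCCCCCCCCCCCCC2CC(=O)CC(=O)C2)C1
F7 | step 7 | 1,14-bis(3-methoxy-5-oxocyclohex-3-en-1-yl)tetradecane | COC1=CC(=O)CC(CCCCCCCCCCCCCCC2CC(=O)C=C(OC)C2)C1
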